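## Retrosynthetic overview

- The strategy rests on the pyranone ring O1–C2–C3–C4–C4a–C8a of the 4-phenylchroman-2-one: O1/C8a and C4a are an ortho-hydroxy/iodo pair on a fully substituted arene, C2 is carbon monoxide, and C3–C4 are the two carbons of a phenyl alkyne, with phenyl on C4.
- Target 15 ← removal of two MOM ethers ← (R)-dihydrocoumarin 14 ← copper hydride asymmetric 1,4-reduction of 4-phenylcoumarin 12, which sets C4.
- 12 ← 7-O-MOM protection and C3 protodesilylation ← 3-silylcoumarin 10 ← three-component carbonylative annulation of iodophenol 7, silyl alkyne 8 and CO (C4a–C4, C3–C2, C2–O1).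
- 7 ← ring iodination ← mono-C-prenylation ← para-O-MOM protection of 2,4,6-trihydroxybenzophenone 1.
- Ring order: the pyranone is the only ring made (step 4); the phloroglucinol arene and both phenyl rings are bought.

Key step: step 4

Assumption: the sense of induction of the copper hydride catalyst on this 5-substituted 4-phenylcoumarin is to be read from a first run; (R)-DTBM-SEGPHOS is written, and its antipode is taken if that run gives the S product.

## Route

Step 1
Reactants: 1 2,4,6-trihydroxybenzophenone; 2 chloromethyl methyl ether
Product: 3 [2,6-dihydroxy-4-(methoxymethoxy)phenyl](phenyl)methanone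
Conditions: MOMCl (1.0 equiv), K2CO3 (1.0 equiv), acetone, 0 °C → rt
Reagents that add atoms: chloromethyl methyl ether, COCCl
Why: Williamson-type O-alkylation, in which the 4-OH (para to the carbonyl, the most acidic and least hindered hydroxyl) should be ionised by one equivalent of weak base and etherified in preference to the two hydroxyls that flank the benzoyl group.

Step 2
Reactants: 3 [2,6-dihydroxy-4-(methoxymethoxy)phenyl](phenyl)methanone; 4 prenyl bromide
Product: 5 [2,6-dihydroxy-4-(methoxymethoxy)-3-(3-methylbut-2-en-1-yl)phenyl](phenyl)methanone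
Conditions: prenyl bromide (1.1 equiv), 10% aq. KOH, 0 °C → rt; recovered 3 recycled
Reagents that add atoms: prenyl bromide, CC(C)=CCBr
Why: Phenoxide C-alkylation (C-prenylation of an acylphloroglucinol), in which the hydrogen-bonded oxide centres in water leave the ring carbon ortho to one oxide and para to the other as the nucleophile toward the soft allylic bromide; the two free ring positions of 3 are equivalent, so only one mono-prenyl isomer can form.

Step 3
Reactants: 5 [2,6-dihydroxy-4-(methoxymethoxy)-3-(3-methylbut-2-en-1-yl)phenyl](phenyl)methanone; 6 iodine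
Product: 7 [2,6-dihydroxy-3-iodo-4-(methoxymethoxy)-5-(3-methylbut-2-en-1-yl)phenyl](phenyl)methanone
Conditions: I2 (1.0 equiv), NaHCO3, THF–H2O, 0 °C, short reaction time; Na2S2O3 quench
Reagents that add atoms: iodine, II
Why: Electrophilic aromatic iodination of a phenoxide at the single remaining ring CH, which is ortho/para to three oxygens and should be substituted far faster than iodine attacks the trisubstituted alkene, so that one equivalent in the cold leaves no iodine for iodoetherification.

Step 4
Reactants: 7 [2,6-dihydroxy-3-iodo-4-(methoxymethoxy)-5-(3-methylbut-2-en-1-yl)phenyl](phenyl)methanone; 8 1-phenyl-2-(trimethylsilyl)acetylene; 9 carbon monoxide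
Product: 10 8-benzoyl-7-hydroxy-5-(methoxymethoxy)-6-(3-methylbut-2-en-1-yl)-4-phenyl-3-(trimethylsilyl)-2H-chromen-2-one
Conditions: Pd(OAc)2 (5 mol %), pyridine (2 equiv), n-Bu4NCl (1 equiv), CO (1 atm), 8 (5 equiv), DMF, 120 °C
Reagents that add atoms: 1-phenyl-2-(trimethylsilyl)acetylene, C[Si](C)(C)C#Cc1ccccc1; carbon monoxide, [C-]#[O+]
Why: This is a Larock-type palladium-catalysed carbonylative annulation of an ortho-iodophenol with an internal alkyne, a known route to 3,4-disubstituted coumarins: Pd(0) inserts into the C–I bond, the aryl–Pd bond adds syn across alkyne 8 with the aryl carbon bonding to the phenyl-bearing carbon (C4a–C4), CO inserts into the vinyl–Pd bond (C3–C2), and the neighbouring phenol oxygen displaces palladium from the acyl group (C2–O1). The pyranone ring closes in this last event as a six-membered lactonisation (6-exo-trig acyl substitution, equivalent to C–O reductive elimination from a seven-membered oxapalladacycle), which returns Pd(0). No stereocentre is formed. Alkyne insertion must come before CO insertion, which the low CO pressure and the excess of alkyne should secure, since carbonylation of aryl–Pd is reversible and carbopalladation is not. The orientation of the alkyne is set by the bulky trimethylsilyl group, which takes the position next to palladium and so ends on C3 with phenyl on C4. The site of lactonisation is fixed by the substrate, in which only the 2-OH is ortho to iodine, the other flank being the MOM ether and the 6-OH being out of reach; the prenyl alkene, benzoyl group and MOM ether are spectators.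

Step 5
Reactants: 10 8-benzoyl-7-hydroxy-5-(methoxymethoxy)-6-(3-methylbut-2-en-1-yl)-4-phenyl-3-(trimethylsilyl)-2H-chromen-2-one
Product: 11 8-benzoyl-7-hydroxy-5-(methoxymethoxy)-6-(3-methylbut-2-en-1-yl)-4-phenyl-2H-chromen-2-one
Conditions: TBAF (3 equiv), wet THF, 0 °C → rt; aq. NH4Cl
Reagents that add atoms: none
Why: Fluoride-induced protodesilylation of an α-silyl enoate, in which fluoride attacks silicon and the C3–Si bond is replaced by C3–H next to the lactone carbonyl; any material that had already lost silicon in step 4 converges on the same product.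

Step 6
Reactants: 11 8-benzoyl-7-hydroxy-5-(methoxymethoxy)-6-(3-methylbut-2-en-1-yl)-4-phenyl-2H-chromen-2-one; 2 chloromethyl methyl ether
Product: 12 8-benzoyl-5,7-bis(methoxymethoxy)-6-(3-methylbut-2-en-1-yl)-4-phenyl-2H-chromen-2-one
Conditions: NaH, MOMCl, DMF, 0 °C → rt
Reagents that add atoms: chloromethyl methyl ether, COCCl
Why: Williamson-type O-alkylation of the sodium phenoxide of the only free hydroxyl, which removes the acidic proton before the copper hydride step and leaves the benzoyl carbonyl twisted between two ortho oxygen substituents.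

Step 7
Reactants: 12 8-benzoyl-5,7-bis(methoxymethoxy)-6-(3-methylbut-2-en-1-yl)-4-phenyl-2H-chromen-2-one
Product: 14 (4R)-8-benzoyl-5,7-bis(methoxymethoxy)-6-(3-methylbut-2-en-1-yl)-4-phenylchroman-2-one, via silyl ketene acetal 13 (not isolated)
Conditions: Cu(OAc)2·H2O (5 mol %), (R)-DTBM-SEGPHOS (5.5 mol %), (EtO)2MeSiH (3 equiv), toluene, 0 °C → rt; then aq. NH4F
Reagents that add atoms: none
Why: Copper hydride-catalysed asymmetric conjugate reduction, known for 4-arylcoumarins, in which the ligated Cu–H should deliver hydride to the Si face of C4 (C4a > Ph > C3) under control of the chiral bisphosphine to set the R centre, the copper enolate is silylated to ketene acetal 13 and hydrolysed on work-up; without a proton source the lactone stays masked as 13 and should not be reduced further, and the benzoyl carbonyl is shielded by its two ortho oxygens.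

Step 8
Reactants: 14 (4R)-8-benzoyl-5,7-bis(methoxymethoxy)-6-(3-methylbut-2-en-1-yl)-4-phenylchroman-2-one
Product: 15 (4R)-8-benzoyl-5,7-dihydroxy-6-(3-methylbut-2-en-1-yl)-4-phenylchroman-2-one
Conditions: 3 M aq. HCl, THF, 40 °C
Reagents that add atoms: none
Why: Acid hydrolysis of the two aryl MOM acetals, in which C4 (not α to a carbonyl) should not epimerise, the absence of an alcohol solvent avoids transesterification of the lactone, and mild aqueous acid is chosen to keep the prenyl group from cyclising onto the freed phenols.

## Compound list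

1 | 2,4,6-trihydroxybenzophenone | O=C(c1ccccc1)c1c(O)cc(O)cc1O | starting material
2 | chloromethyl methyl ether | COCCl | starting material
3 | [2,6-dihydroxy-4-(methoxymethoxy)phenyl](phenyl)methanone | O=C(c1ccccc1)c1c(O)cc(OCOC)cc1O | intermediate
4 | prenyl bromide (1-bromo-3-methylbut-2-ene) | CC(C)=CCBr | starting material
5 | [2,6-dihydroxy-4-(methoxymethoxy)-3-(3-methylbut-2-en-1-yl)phenyl](phenyl)methanone | CC(C)=CCc1c(O)c(C(=O)c2ccccc2)c(O)cc1OCOC | intermediate
6 | iodine | II | starting material
7 | [2,6-dihydroxy-3-iodo-4-(methoxymethoxy)-5-(3-methylbut-2-en-1-yl)phenyl](phenyl)methanone | CC(C)=CCc1c(O)c(C(=O)c2ccccc2)c(O)c(I)c1OCOC | intermediate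
8 | 1-phenyl-2-(trimethylsilyl)acetylene | C[Si](C)(C)C#Cc1ccccc1 | starting material
9 | carbon monoxide | [C-]#[O+] | starting material
10 | 8-benzoyl-7-hydroxy-5-(methoxymethoxy)-6-(3-methylbut-2-en-1-yl)-4-phenyl-3-(trimethylsilyl)-2H-chromen-2-one | CC(C)=CCc1c(O)c(C(=O)c2ccccc2)c2oc(=O)c([Si](C)(C)C)c(-c3ccccc3)c2c1OCOC | intermediate
11 | 8-benzoyl-7-hydroxy-5-(methoxymethoxy)-6-(3-methylbut-2-en-1-yl)-4-phenyl-2H-chromen-2-one | CC(C)=CCc1c(O)c(C(=O)c2ccccc2)c2oc(=O)cc(-c3ccccc3)c2c1OCOC | intermediate
12 | 8-benzoyl-5,7-bis(methoxymethoxy)-6-(3-methylbut-2-en-1-yl)-4-phenyl-2H-chromen-2-one | CC(C)=CCc1c(OCOC)c(C(=O)c2ccccc2)c2oc(=O)cc(-c3ccccc3)c2c1OCOC | intermediate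
13 | (4R)-8-benzoyl-2-{[diethoxy(methyl)silyl]oxy}-5,7-bis(methoxymethoxy)-6-(3-methylbut-2-en-1-yl)-4-phenyl-4H-chromene (silyl ketene acetal) | CC(C)=CCc1c(OCOC)c(C(=O)c2ccccc2)c2OC(O[Si](C)(OCC)OCC)=C[C@H](c3ccccc3)c2c1OCOC | intermediate
14 | (4R)-8-benzoyl-5,7-bis(methoxymethoxy)-6-(3-methylbut-2-en-1-yl)-4-phenylchroman-2-one | CC(C)=CCc1c(OCOC)c(C(=O)c2ccccc2)c2c(c1OCOC)[C@@H](c1ccccc1)CC(=O)O2 | intermediate
15 | (4R)-8-benzoyl-5,7-dihydroxy-6-(3-methylbut-2-en-1-yl)-4-phenylchroman-2-one | CC(C)=CCc1c(O)c(C(=O)c2ccccc2)c2c(c1O)[C@@H](c1ccccc1)CC(=O)O2 | target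

## Step count and risks

Total steps: 8. Longest linear sequence: 8 (from 1).

The three steps most likely to fail:

1. Step 4 (key step). The aryl–palladium centre sits between a hydroxyl and a MOM ether on an electron-rich ring, so carbopalladation of the bulky silyl alkyne may be slow. CO insertion could then run ahead and the aroyl–palladium species be trapped by phenols, the C–I bond could be reduced, or the alkyne could lose silicon before it inserts. The fallback sets out from 5 and comes back at 11, forming the same pyranone ring without palladium or iodine. Esterification of the less hindered hydroxyl of 5 (the one next to the ring CH) with phenylpropiolic acid (DCC, DMAP, CH2Cl2) should give 2-benzoyl-3-hydroxy-5-(methoxymethoxy)-4-(3-methylbut-2-en-1-yl)phenyl 3-phenylpropiolate F1. Gold(I)-catalysed intramolecular hydroarylation of this aryl alkynoate (Ph3PAuNTf2, 1,2-dichloroethane, rt), a known coumarin synthesis for electron-rich arenes, should then let the only free ring carbon attack the activated alkyne in a 6-endo-dig sense and give 11 directly, so that steps 3 to 5 are bypassed.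

2. Step 7. Hydride delivery to C4 is hindered by the peri MOM ether and the twisted 4-phenyl group, so turnover may be slow. 1,2-Reduction of the benzoyl or lactone carbonyl may then compete, and the two faces of C4 may be poorly discriminated. The fallback sets out from 12 and comes back at 14, moving the stereo-determining event to a carboxylate-directed hydrogenation. Opening the lactone with NaOH in aqueous methanol should give disodium (2Z)-3-[3-benzoyl-4,6-bis(methoxymethoxy)-5-(3-methylbut-2-en-1-yl)-2-oxidophenyl]-3-phenylprop-2-enoate F2. Asymmetric hydrogenation of this salt with a rhodium(I)–chiral diphosphine catalyst (H2, MeOH; ligand antipode chosen for the R product), a known way to reduce ring-opened 4-arylcoumarins, should give disodium (3R)-3-[3-benzoyl-4,6-bis(methoxymethoxy)-5-(3-methylbut-2-en-1-yl)-2-oxidophenyl]-3-phenylpropanoate F3. The isolated prenyl alkene and the diaryl ketone are not directed substrates and should be left alone. Acidification with acetic acid relactonises F3 to 14.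

3. Step 3. Iodine may be consumed at the prenyl alkene, with the neighbouring hydroxyl or the MOM oxygen closing onto the iodonium ion (iodoetherification), in competition with ring substitution. The fallback sets out from 3 and comes back at 7 by reversing the order, so that no electrophilic iodine meets the alkene. Iodination of 3 (I2, 1.0 equiv, NaHCO3, THF–H2O, 0 °C; the two ring positions are equivalent) should give [2,6-dihydroxy-3-iodo-4-(methoxymethoxy)phenyl](phenyl)methanone F4. C-Prenylation of F4 at the one remaining ring CH (prenyl bromide, 10% aq. KOH, 0 °C → rt) should then give 7.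

## Further compounds

F1 | step 4 | 2-benzoyl-3-hydroxy-5-(methoxymethoxy)-4-(3-methylbut-2-en-1-yl)phenyl 3-phenylpropiolate | CC(C)=CCc1c(O)c(C(=O)c2ccccc2)c(OC(=O)C#Cc2ccccc2)cc1OCOC
F2 | step 7 | disodium (2Z)-3-[3-benzoyl-4,6-bis(methoxymethoxy)-5-(3-methylbut-2-en-1-yl)-2-oxidophenyl]-3-phenylprop-2-enoate | [Na+].[Na+].[O-]C(=O)/C=C(/c1ccccc1)c1c([O-])c(C(=O)c2ccccc2)c(OCOC)c(CC=C(C)C)c1OCOC
F3 | step 7 | disodium (3R)-3-[3-benzoyl-4,6-bis(methoxymethoxy)-5-(3-methylbut-2-en-1-yl)-2-oxidophenyl]-3-phenylpropanoate | [Na+].[Na+].[O-]C(=O)C[C@H](c1ccccc1)c1c([O-])c(C(=O)c2ccccc2)c(OCOC)c(CC=C(C)C)c1OCOC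
F4 | step 3 | [2,6-dihydroxy-3-iodo-4-(methoxymethoxy)phenyl](phenyl)methanone | O=C(c1ccccc1)c1c(O)cc(OCOC)c(I)c1O
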